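**Strategy.** Everything rests on cutting the C7–C11 bond of the α-methylene γ-lactone. The target carries, on the ten-membered ring, the lactone oxygen on C6, the lactone carbon C11 on C7 and a free hydroxyl on C8. C7–C8 is therefore carried as a trans epoxide and C11 as the phosphonoacetate carbanion of an ester on O6. One operation (5-exo epoxide opening, then in-flask methylenation) forms C7–C11, closes the lactone, sets C7 by inversion, frees the C8 hydroxyl and installs the methylidene. The precursor is an acyclic, Sharpless-resolved epoxy alcohol ester bearing a C9 acetal and a Z vinyl iodide, which afterwards close the ten-membered ring by a Nozaki–Hiyama–Kishi reaction.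

Key step: step 6

Remark: carbons are numbered as in germacranolides (C6 bears the lactone oxygen, C7 the lactone carbon C11, C8 the hydroxyl, C9 the ester; C1=C10 is the Z olefin, C4=C5 the E olefin); compounds 1, 4, 8 and 16 are taken as commercial.

Step 1
Reactants: 1 pent-4-yn-1-ol
Product: 2 pent-4-ynal
Conditions: TEMPO (cat.), PhI(OAc)2, CH2Cl2, 23 °C
Reagents that add atoms: none
Why: The oxoammonium-mediated (TEMPO) alcohol oxidation stops at the aldehyde and leaves the terminal alkyne untouched, and no stereocenter is formed.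

Step 2
Reactants: 2 pent-4-ynal
Product: 3 (5Z)-6-iodohept-5-en-1-yne
Conditions: [Ph3PEt]I, n-BuLi, THF, 23 °C; I2, −78 °C; NaN(SiMe3)2, −20 °C; then 2, −78 → 0 °C
Reagents that add atoms: ethyltriphenylphosphonium iodide, CC[P+](c1ccccc1)(c1ccccc1)c1ccccc1.[I-]; iodine, II
Why: The Stork–Zhao-type Wittig olefination with the α-iodo ylide Ph3P=C(I)CH3 is known to give (Z)-2-iodoalk-2-enes from aliphatic aldehydes under kinetic control, which places iodine cis to the chain and so fixes the later Z geometry of C1=C10.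

Step 3
Reactants: 3 (5Z)-6-iodohept-5-en-1-yne; 4 (2E)-4,4-dimethoxybut-2-enal
Product: 6 rac-(2E,5E,9Z)-10-iodo-1,1-dimethoxy-6-methylundeca-2,5,9-trien-4-ol, via alkenylalane 5 (not isolated)
Conditions: Me3Al, Cp2ZrCl2 (cat.), CH2Cl2, 0 → 23 °C; volatiles removed; then 4, THF, −78 → 0 °C
Reagents that add atoms: trimethylaluminium, C[Al](C)C
Why: Negishi zirconium-catalysed methylalumination adds methyl and aluminium syn across the terminal alkyne with methyl on the internal carbon (this sets the E olefin C4=C5 and C15), and the alkenylalane then adds 1,2 to the enal with retention of geometry, giving the C6 carbinol as a racemate that is resolved in step 4.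

Step 4
Reactants: 6 rac-(2E,5E,9Z)-10-iodo-1,1-dimethoxy-6-methylundeca-2,5,9-trien-4-ol
Product: 7 (1S,2E,6Z)-1-[(2S,3R)-3-(dimethoxymethyl)oxiran-2-yl]-7-iodo-3-methylocta-2,6-dien-1-ol
Conditions: Ti(OiPr)4, L-(+)-DIPT, TBHP (0.6 equiv), 4 Å MS, CH2Cl2, −20 °C
Reagents that add atoms: tert-butyl hydroperoxide, CC(C)(C)OO
Why: Sharpless asymmetric epoxidation run as a kinetic resolution: with L-(+)-DIPT the (R)-enantiomer of 6 should be epoxidised fast at C7=C8 from the face that gives the erythro (2S,3R)-oxiranyl carbinol, so C6, C7 and C8 are set together under reagent control, while the slow (S)-enantiomer (separated) and the C4=C5 olefin, whose methyl group cis to the carbinol causes allylic 1,3-strain in the titanium-bound transition state, stay untouched.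

Step 5
Reactants: 7 (1S,2E,6Z)-1-[(2S,3R)-3-(dimethoxymethyl)oxiran-2-yl]-7-iodo-3-methylocta-2,6-dien-1-ol; 8 (diethoxyphosphoryl)acetic acid
Product: 9 (1S,2E,6Z)-1-[(2S,3R)-3-(dimethoxymethyl)oxiran-2-yl]-7-iodo-3-methylocta-2,6-dien-1-yl (diethoxyphosphoryl)acetate
Conditions: DCC, DMAP (cat.), CH2Cl2, 0 → 23 °C
Reagents that add atoms: none
Why: Steglich esterification acylates the secondary epoxy alcohol under neutral conditions without epoxide migration and places C11 and C12 as a tether on O6, with no stereocenter touched.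

Step 6
Reactants: 9 (1S,2E,6Z)-1-[(2S,3R)-3-(dimethoxymethyl)oxiran-2-yl]-7-iodo-3-methylocta-2,6-dien-1-yl (diethoxyphosphoryl)acetate
Product: 11 (4S,5S)-4-[(1R)-1-hydroxy-2,2-dimethoxyethyl]-5-[(1E,5Z)-6-iodo-2-methylhepta-1,5-dien-1-yl]-3-methylideneoxolan-2-one, via phosphono lactone 10 (not isolated)
Conditions: NaH, THF/DMF, 0 → 45 °C; then (CH2O)n, 23 °C
Reagents that add atoms: formaldehyde (as paraformaldehyde), C=O
Why: NaH deprotonates the phosphonoacetate at C11, this phosphoryl- and ester-stabilised carbanion opens the epoxide at its proximal carbon C7 by intramolecular SN2 attack anti to the C7–O bond, the C8 alkoxide so formed takes the acidic C11 proton of α-phosphono lactone 10, and the resulting phosphonate carbanion undergoes Horner–Wadsworth–Emmons olefination with formaldehyde to the exocyclic methylidene. The closest known reaction type is the base-induced epoxide-opening lactonisation of malonate and sulfonylacetate esters of 2,3-epoxy alcohols, joined here to the standard methylenation of α-phosphono γ-lactones. The γ-lactone (O, C6, C7, C11, C12) closes in the 5-exo-tet mode. C7 is set by inversion of the Sharpless-derived oxirane carbon (C11 enters trans to O6 of the erythro epoxy alcohol, hence the trans ring fusion), C8 keeps its configuration and appears as the free hydroxyl, and C6 is untouched. The step needs attack at C7 (5-exo) over C8 (6-endo) and C- over O-alkylation, which should be secured by the shorter tether path, by the C9 acetal that retards SN2 at C8, and by the soft doubly stabilised carbanion, whose phosphoryl group also frees C11 from the planar ester-enolate geometry that disfavours 5-(enolendo) closures. Phosphoryl transfer from C11 to O8, the cyclopropanation pathway of phosphonoacetates with epoxides, is held back by the mild temperature, the fast proton shift from C11 to O8 and the immediate olefination.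

Step 7
Reactants: 11 (4S,5S)-4-[(1R)-1-hydroxy-2,2-dimethoxyethyl]-5-[(1E,5Z)-6-iodo-2-methylhepta-1,5-dien-1-yl]-3-methylideneoxolan-2-one
Product: 14 (2R)-2-[(2S,3R)-2-[(1E,5Z)-6-iodo-2-methylhepta-1,5-dien-1-yl]-4-methylidene-5-oxooxolan-3-yl]-2-(triethylsilyloxy)acetaldehyde, via silyl ether acetal 12 (not isolated), via lutidinium salt 13 (not isolated)
Conditions: TESOTf, 2,6-lutidine, CH2Cl2, 0 → 23 °C; then H2O
Reagents that add atoms: triethylsilyl trifluoromethanesulfonate, CC[Si](CC)(CC)OS(=O)(=O)C(F)(F)F; water, O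
Why: The silyl triflate with 2,6-lutidine first silylates the C8 hydroxyl and then cleaves the dimethyl acetal by the known chemoselective silyl triflate/pyridine base method through a pyridinium N,O-acetal that is hydrolysed on adding water, so the C9 aldehyde is unmasked without protic acid and the TES ether, the allylic lactone and the C8 stereocenter should be kept.

Step 8
Reactants: 14 (2R)-2-[(2S,3R)-2-[(1E,5Z)-6-iodo-2-methylhepta-1,5-dien-1-yl]-4-methylidene-5-oxooxolan-3-yl]-2-(triethylsilyloxy)acetaldehyde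
Product: 15 (3aR,4R,5R,6Z,10E,11aS)-5-hydroxy-6,10-dimethyl-3-methylidene-4-(triethylsilyloxy)-3a,4,5,8,9,11a-hexahydrocyclodeca[b]furan-2(3H)-one
Conditions: CrCl2 (excess), NiCl2 (cat.), DMSO/THF, 23 °C, high dilution, slow addition of 14
Reagents that add atoms: none
Why: In this Nozaki–Hiyama–Kishi ring closure zerovalent nickel inserts into the vinyl C–I bond with retention of the Z geometry, transmetalation gives an alkenyl species of trivalent chromium that adds to the aldehyde to form C9–C10 and the ten-membered ring, and the new carbinol C9 is expected to be R because the closing ring places the chromium-bound oxygen and the OTES group both on its periphery with H8 and H9 anti, the arrangement of 8,9-trans-dioxygenated melampolides.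

Step 9
Reactants: 16 angelic acid, (2Z)-2-methylbut-2-enoic acid
Product: 17 (2Z)-2-methylbut-2-en-1-ol
Conditions: LiAlH4, Et2O, 0 °C
Reagents that add atoms: none
Why: Hydride reduction of the carboxylic acid with LiAlH4 gives the allylic alcohol by 1,2-addition without touching or isomerising the trisubstituted Z olefin.

Step 10
Reactants: 17 (2Z)-2-methylbut-2-en-1-ol
Product: 18 [(2S,3R)-2,3-dimethyloxiran-2-yl]methanol
Conditions: Ti(OiPr)4, L-(+)-DET, TBHP, 4 Å MS, CH2Cl2, −20 °C
Reagents that add atoms: tert-butyl hydroperoxide, CC(C)(C)OO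
Why: Sharpless asymmetric epoxidation of the primary allylic alcohol with L-(+)-DET should deliver oxygen under reagent control to the face that gives the (2S,3R)-epoxide, and the Z olefin geometry is carried over into the cis relation of CH2OH and the C3 methyl group.

Step 11
Reactants: 18 [(2S,3R)-2,3-dimethyloxiran-2-yl]methanol
Product: 19 (2R,3R)-2,3-dimethyloxirane-2-carboxylic acid
Conditions: RuCl3 (cat.), NaIO4, CCl4/MeCN/H2O, 23 °C
Reagents that add atoms: sodium periodate, [Na+].[O-]I(=O)(=O)=O; water, O
Why: RuO4 generated from RuCl3 and NaIO4 oxidises the primary alcohol of a 2,3-epoxy alcohol to the glycidic acid without opening the epoxide, so both stereocenters are kept (the C2 descriptor changes only by priority).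

Step 12
Reactants: 15 (3aR,4R,5R,6Z,10E,11aS)-5-hydroxy-6,10-dimethyl-3-methylidene-4-(triethylsilyloxy)-3a,4,5,8,9,11a-hexahydrocyclodeca[b]furan-2(3H)-one; 19 (2R,3R)-2,3-dimethyloxirane-2-carboxylic acid
Product: 21 (3aR,4R,5R,6Z,10E,11aS)-6,10-dimethyl-3-methylidene-2-oxo-4-(triethylsilyloxy)-2,3,3a,4,5,8,9,11a-octahydrocyclodeca[b]furan-5-yl (2R,3R)-2,3-dimethyloxirane-2-carboxylate, via mixed anhydride 20 (not isolated)
Conditions: 19, 2,4,6-trichlorobenzoyl chloride, Et3N, toluene, 23 °C; then 15, DMAP, 23 → 40 °C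
Reagents that add atoms: none
Why: Yamaguchi esterification through the mixed anhydride acylates the hindered allylic C9 hydroxyl with the α-quaternary acid with retention at C9 and at both epoxide carbons, the C8 oxygen being blocked as its TES ether.

Step 13
Reactants: 21 (3aR,4R,5R,6Z,10E,11aS)-6,10-dimethyl-3-methylidene-2-oxo-4-(triethylsilyloxy)-2,3,3a,4,5,8,9,11a-octahydrocyclodeca[b]furan-5-yl (2R,3R)-2,3-dimethyloxirane-2-carboxylate
Product: 22 (3aS,4R,5R,6Z,10E,11aS)-4-hydroxy-6,10-dimethyl-3-methylidene-2-oxo-2,3,3a,4,5,8,9,11a-octahydrocyclodeca[b]furan-5-yl (2R,3R)-2,3-dimethyloxirane-2-carboxylate (target)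
Conditions: HF·pyridine, pyridine, THF, 0 °C
Reagents that add atoms: none
Why: Fluoride-mediated desilylation with buffered HF·pyridine should cleave the secondary TES ether without opening the glycidic ester or adding to the methylidene lactone, and the weakly acidic medium avoids acyl migration from O9 to O8.

**Compound list**

1 | pent-4-yn-1-ol | C#CCCCO | starting material
2 | pent-4-ynal | C#CCCC=O | intermediate
3 | (5Z)-6-iodohept-5-en-1-yne | C#CCC/C=C(/C)I | intermediate
4 | (2E)-4,4-dimethoxybut-2-enal | COC(OC)/C=C/C=O | starting material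
5 | [(1E,5Z)-6-iodo-2-methylhepta-1,5-dien-1-yl]dimethylalane (not isolated) | C[Al](C)/C=C(\C)CC/C=C(/C)I | intermediate
6 | rac-(2E,5E,9Z)-10-iodo-1,1-dimethoxy-6-methylundeca-2,5,9-trien-4-ol | COC(OC)/C=C/C(O)/C=C(\C)CC/C=C(/C)I | intermediate
7 | (1S,2E,6Z)-1-[(2S,3R)-3-(dimethoxymethyl)oxiran-2-yl]-7-iodo-3-methylocta-2,6-dien-1-ol | COC(OC)[C@@H]1O[C@H]1[C@@H](O)/C=C(\C)CC/C=C(/C)I | intermediate
8 | (diethoxyphosphoryl)acetic acid | OC(=O)CP(=O)(OCC)OCC | starting material
9 | (1S,2E,6Z)-1-[(2S,3R)-3-(dimethoxymethyl)oxiran-2-yl]-7-iodo-3-methylocta-2,6-dien-1-yl (diethoxyphosphoryl)acetate | COC(OC)[C@@H]1O[C@H]1[C@@H](OC(=O)CP(=O)(OCC)OCC)/C=C(\C)CC/C=C(/C)I | intermediate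
10 | diethyl [(4S,5S)-4-[(1R)-1-hydroxy-2,2-dimethoxyethyl]-5-[(1E,5Z)-6-iodo-2-methylhepta-1,5-dien-1-yl]-2-oxooxolan-3-yl]phosphonate, C3 epimers, present as its sodium salt (not isolated) | COC(OC)[C@H](O)[C@@H]1C(P(=O)(OCC)OCC)C(=O)O[C@H]1/C=C(\C)CC/C=C(/C)I | intermediate
11 | (4S,5S)-4-[(1R)-1-hydroxy-2,2-dimethoxyethyl]-5-[(1E,5Z)-6-iodo-2-methylhepta-1,5-dien-1-yl]-3-methylideneoxolan-2-one | COC(OC)[C@H](O)[C@@H]1C(=C)C(=O)O[C@H]1/C=C(\C)CC/C=C(/C)I | intermediate
12 | (4R,5S)-4-[(1R)-2,2-dimethoxy-1-(triethylsilyloxy)ethyl]-5-[(1E,5Z)-6-iodo-2-methylhepta-1,5-dien-1-yl]-3-methylideneoxolan-2-one (not isolated) | COC(OC)[C@H](O[Si](CC)(CC)CC)[C@@H]1C(=C)C(=O)O[C@H]1/C=C(\C)CC/C=C(/C)I | intermediate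
13 | 1-[(2R)-1-methoxy-2-[(2S,3R)-2-[(1E,5Z)-6-iodo-2-methylhepta-1,5-dien-1-yl]-4-methylidene-5-oxooxolan-3-yl]-2-(triethylsilyloxy)ethyl]-2,6-dimethylpyridin-1-ium trifluoromethanesulfonate, both epimers at the N,O-acetal carbon (not isolated) | COC([n+]2c(C)cccc2C)[C@H](O[Si](CC)(CC)CC)[C@@H]1C(=C)C(=O)O[C@H]1/C=C(\C)CC/C=C(/C)I.[O-]S(=O)(=O)C(F)(F)F | intermediate
14 | (2R)-2-[(2S,3R)-2-[(1E,5Z)-6-iodo-2-methylhepta-1,5-dien-1-yl]-4-methylidene-5-oxooxolan-3-yl]-2-(triethylsilyloxy)acetaldehyde | O=C[C@H](O[Si](CC)(CC)CC)[C@@H]1C(=C)C(=O)O[C@H]1/C=C(\C)CC/C=C(/C)I | intermediate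
15 | (3aR,4R,5R,6Z,10E,11aS)-5-hydroxy-6,10-dimethyl-3-methylidene-4-(triethylsilyloxy)-3a,4,5,8,9,11a-hexahydrocyclodeca[b]furan-2(3H)-one | C=C1C(=O)O[C@H]2/C=C(\C)CC/C=C(/C)[C@@H](O)[C@H](O[Si](CC)(CC)CC)[C@H]12 | intermediate
16 | angelic acid, (2Z)-2-methylbut-2-enoic acid | C/C=C(/C)C(=O)O | starting material
17 | (2Z)-2-methylbut-2-en-1-ol | C/C=C(/C)CO | intermediate
18 | [(2S,3R)-2,3-dimethyloxiran-2-yl]methanol | OC[C@]1(C)O[C@@H]1C | intermediate
19 | (2R,3R)-2,3-dimethyloxirane-2-carboxylic acid | OC(=O)[C@]1(C)O[C@@H]1C | intermediate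
20 | (2R,3R)-2,3-dimethyloxirane-2-carboxylic 2,4,6-trichlorobenzoic anhydride (not isolated) | O=C(OC(=O)[C@]1(C)O[C@@H]1C)c1c(Cl)cc(Cl)cc1Cl | intermediate
21 | (3aR,4R,5R,6Z,10E,11aS)-6,10-dimethyl-3-methylidene-2-oxo-4-(triethylsilyloxy)-2,3,3a,4,5,8,9,11a-octahydrocyclodeca[b]furan-5-yl (2R,3R)-2,3-dimethyloxirane-2-carboxylate | C=C1C(=O)O[C@H]2/C=C(\C)CC/C=C(/C)[C@@H](OC(=O)[C@]3(C)O[C@@H]3C)[C@H](O[Si](CC)(CC)CC)[C@H]12 | intermediate
22 | (3aS,4R,5R,6Z,10E,11aS)-4-hydroxy-6,10-dimethyl-3-methylidene-2-oxo-2,3,3a,4,5,8,9,11a-octahydrocyclodeca[b]furan-5-yl (2R,3R)-2,3-dimethyloxirane-2-carboxylate | C=C1C(=O)O[C@H]2/C=C(\C)CC/C=C(/C)[C@@H](OC(=O)[C@]3(C)O[C@@H]3C)[C@H](O)[C@H]12 | target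

**Step count.** Total: 13 steps (10 in the main line, 3 for acid 19). Longest linear sequence: 10 steps (steps 1 to 8, 12 and 13).

**Steps most likely to fail**

Step 8. Ten-membered ring closure is strained, so intermolecular coupling may compete. Facial selectivity at the aldehyde may also be poor or reversed, since Felkin–Anh addition to the α-silyloxy aldehyde would favour the 9S carbinol. The fallback sets out from 14. The closure is run in the same way, and if its main carbinol is the 9S epimer (3aR,4R,5S,6Z,10E,11aS)-5-hydroxy-6,10-dimethyl-3-methylidene-4-(triethylsilyloxy)-3a,4,5,8,9,11a-hexahydrocyclodeca[b]furan-2(3H)-one F1, this is esterified with acid 19 under Mitsunobu conditions (PPh3, DIAD, toluene, 0 °C). The carboxylate should displace the activated C9 oxygen with inversion, so C9 is then set by SN2 displacement instead of by the ring closure, and the route is rejoined at 21.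

Step 6. The carbanion may attack slowly or in the wrong direction: 6-endo opening at C8, phosphoryl transfer to O8 followed by cyclopropane closure, or failure of the 5-(enolendo) alkylation. The fallback replaces the carbanion by a radical and sets out from 7. Esterification with propiolic acid (DCC, CH2Cl2, −20 °C) should give (1S,2E,6Z)-1-[(2S,3R)-3-(dimethoxymethyl)oxiran-2-yl]-7-iodo-3-methylocta-2,6-dien-1-yl prop-2-ynoate F2. Cp2TiCl (trivalent titanium, made from Cp2TiCl2 and zinc dust in THF) should then open the epoxide homolytically to the C7 radical with the titanium-bound oxygen on C8. This radical closes 5-exo-dig onto the alkynoate α-carbon, and hydrogen transfer to the vinyl radical and aqueous work-up return the route at 11. The trans ring fusion then rests on the preference of the substituents on C6 and C7, not on inversion.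

Step 4. Chemoselectivity between the two allylic olefins may be lost, epoxidation of the acetal-bearing olefin may be slow, and the resolution discards half of the material by design. The fallback sets out from 4 and makes the epoxide before the carbinol. NaBH4 (MeOH, 0 °C) reduces 4 to (2E)-4,4-dimethoxybut-2-en-1-ol F3. Sharpless epoxidation of this primary allylic alcohol with L-(+)-DET should give [(2S,3R)-3-(dimethoxymethyl)oxiran-2-yl]methanol F4. Oxidation (SO3·pyridine, DMSO, Et3N) gives (2R,3R)-3-(dimethoxymethyl)oxirane-2-carbaldehyde F5. Addition of alkenylalane 5 to F5, with Felkin–Anh attack anti to the epoxide C–O bond, should give the erythro carbinol, and the route is rejoined at 7 with no resolution needed.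

Further compounds
F1 | step 8 | (3aR,4R,5S,6Z,10E,11aS)-5-hydroxy-6,10-dimethyl-3-methylidene-4-(triethylsilyloxy)-3a,4,5,8,9,11a-hexahydrocyclodeca[b]furan-2(3H)-one | C=C1C(=O)O[C@H]2/C=C(\C)CC/C=C(/C)[C@H](O)[C@H](O[Si](CC)(CC)CC)[C@H]12
F2 | step 6 | (1S,2E,6Z)-1-[(2S,3R)-3-(dimethoxymethyl)oxiran-2-yl]-7-iodo-3-methylocta-2,6-dien-1-yl prop-2-ynoate | COC(OC)[C@@H]1O[C@H]1[C@@H](OC(=O)C#C)/C=C(\C)CC/C=C(/C)I
F3 | step 4 | (2E)-4,4-dimethoxybut-2-en-1-ol | COC(OC)/C=C/CO
F4 | step 4 | [(2S,3R)-3-(dimethoxymethyl)oxiran-2-yl]methanol | COC(OC)[C@@H]1O[C@H]1CO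
F5 | step 4 | (2R,3R)-3-(dimethoxymethyl)oxirane-2-carbaldehyde | COC(OC)[C@@H]1O[C@H]1C=O
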